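## Retrosynthetic overview

1. The target comes from a bicyclic epoxy-ene-dione by hydroxyl-directed reduction of the C5 ketone; the ene-dione is released by acid from a dimethyl ketal and a tert-butyl ester.
2. Late C3–C1′ bond: Stille coupling of the α-bromo-enone core, already carrying the acid side chain, with an (E)-heptenylstannane (fragment C, from hept-1-yne).
3. Side-chain C=C: ozonolysis of a ring allyl group and Wittig reaction with a C4 phosphorane (fragment B, from 2-bromopropanoyl bromide).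
4. Core (fragment A): tartrate-controlled nucleophilic epoxidation of a quinone monoketal, which comes from dearomatising a tetrasubstituted 4-methoxyphenol built on hydroquinone by bromination, directed lithiation–formylation and Claisen rearrangement.
5. Ring order: the carbocycle is the benzene ring of hydroquinone and is never built; the oxirane is the only ring formed (step 7).

Assumption: diisopropyl D-tartrate is taken to give the (1S,6R) oxirane in step 7; if the first run shows the opposite sense, the L-ester is used and nothing else changes.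

## Route

Step 1
Reactants: 1 hydroquinone (benzene-1,4-diol)
Product: 2 4-methoxyphenol
Conditions: MeOH, H2SO4, NaNO2 (cat.), rt
Reagents that add atoms: methanol, CO
Why: Acid-catalysed mono-etherification in which catalytic nitrite shuttles hydroquinone through the quinone, the only species that adds methanol, so the reaction stops at the monomethyl ether.

Step 2
Reactants: 2 4-methoxyphenol
Product: 3 2-bromo-4-methoxyphenol
Conditions: Br2 (1.0 equiv), CH2Cl2, 0 °C
Reagents that add atoms: bromine, BrBr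
Why: Electrophilic aromatic bromination goes ortho to the free hydroxyl, the stronger donor, because its para position is blocked by methoxy.

Step 3
Reactants: 3 2-bromo-4-methoxyphenol; 4 allyl bromide (3-bromoprop-1-ene)
Product: 5 2-bromo-4-methoxy-1-(prop-2-en-1-yloxy)benzene
Conditions: K2CO3, acetone, reflux
Reagents that add atoms: none
Why: Williamson ether synthesis on the phenoxide gives the allyl ether, which protects the phenol during lithiation and is the substrate for the later Claisen rearrangement.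

Step 4
Reactants: 5 2-bromo-4-methoxy-1-(prop-2-en-1-yloxy)benzene
Product: 8 [2-bromo-6-methoxy-3-(prop-2-en-1-yloxy)phenyl]methanol, via aryllithium 6 (not isolated), via benzaldehyde 7 (not isolated)
Conditions: LiN(iPr)2, THF, −78 °C; DMF, −78 → 0 °C; then MeOH, NaBH4, 0 °C
Reagents that add atoms: N,N-dimethylformamide, CN(C)C=O
Why: Directed ortho-metalation by the amide base removes the most acidic ring proton, the one flanked by bromine and methoxy (no halogen–metal exchange), and formylation followed by borohydride reduction in the same flask gives the benzylic alcohol.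

Step 5
Reactants: 8 [2-bromo-6-methoxy-3-(prop-2-en-1-yloxy)phenyl]methanol
Product: 9 2-bromo-3-(hydroxymethyl)-4-methoxy-6-(prop-2-en-1-yl)phenol
Conditions: PhNEt2, 190 °C, sealed tube
Reagents that add atoms: none
Why: Aromatic Claisen rearrangement ([3,3]-sigmatropic shift) delivers the allyl group to the only ortho position that can re-aromatise, since the other carries bromine.

Step 6
Reactants: 9 2-bromo-3-(hydroxymethyl)-4-methoxy-6-(prop-2-en-1-yl)phenol
Product: 10 2-bromo-3-(hydroxymethyl)-4,4-dimethoxy-6-(prop-2-en-1-yl)cyclohexa-2,5-dien-1-one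
Conditions: PhI(OAc)2, MeOH, 0 °C
Reagents that add atoms: methanol, CO
Why: Hypervalent-iodine oxidative dearomatisation of a 4-methoxyphenol, in which methanol traps the phenoxonium ion at the para carbon to give the quinone monoketal.

Step 7
Reactants: 10 2-bromo-3-(hydroxymethyl)-4,4-dimethoxy-6-(prop-2-en-1-yl)cyclohexa-2,5-dien-1-one
Product: 11 (1S,6R)-3-bromo-4-(hydroxymethyl)-5,5-dimethoxy-1-(prop-2-en-1-yl)-7-oxabicyclo[4.1.0]hept-3-en-2-one
Conditions: Ph3COOH, NaN(SiMe3)2, diisopropyl D-tartrate, 4 Å molecular sieves, toluene, −50 °C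
Reagents that add atoms: trityl hydroperoxide, OOC(c1ccccc1)(c1ccccc1)c1ccccc1
Why: Tartrate-mediated asymmetric nucleophilic (Weitz–Scheffer) epoxidation in which the sodium trityl peroxide–tartrate aggregate, held by the substrate alkoxide, attacks the unsubstituted β-carbon of the allyl-bearing enone from one face (the bromo-enone alkene is tetrasubstituted and unreactive), and ring closure sets both oxirane stereocentres as 1S,6R.

Step 8
Reactants: 12 2-bromopropanoyl bromide
Product: 13 tert-butyl 2-bromopropanoate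
Conditions: t-BuOH, pyridine, Et2O, 0 °C → rt
Reagents that add atoms: tert-butanol, CC(C)(C)O
Why: Nucleophilic acyl substitution on the acid bromide installs an ester that survives every later step and is removed by acid at the end.

Step 9
Reactants: 13 tert-butyl 2-bromopropanoate
Product: 14 (1-tert-butoxy-1-oxopropan-2-yl)triphenylphosphonium bromide
Conditions: PPh3, toluene, 90 °C
Reagents that add atoms: triphenylphosphine, c1ccc(cc1)P(c1ccccc1)c1ccccc1
Why: SN2 quaternisation of the phosphine by the activated secondary α-bromo ester.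

Step 10
Reactants: 14 (1-tert-butoxy-1-oxopropan-2-yl)triphenylphosphonium bromide
Product: 15 tert-butyl 2-(triphenyl-λ5-phosphanylidene)propanoate
Conditions: NaOH (aq), CH2Cl2, rt
Reagents that add atoms: none
Why: Deprotonation of the acidic α-C–H of the phosphonium salt gives the stabilised, isolable Wittig ylide.

Step 11
Reactants: 11 (1S,6R)-3-bromo-4-(hydroxymethyl)-5,5-dimethoxy-1-(prop-2-en-1-yl)-7-oxabicyclo[4.1.0]hept-3-en-2-one; 15 tert-butyl 2-(triphenyl-λ5-phosphanylidene)propanoate
Product: 18 tert-butyl (2E)-4-[(1S,6R)-3-bromo-4-(hydroxymethyl)-5,5-dimethoxy-2-oxo-7-oxabicyclo[4.1.0]hept-3-en-1-yl]-2-methylbut-2-enoate, via ozonide 16 (not isolated), via aldehyde 17 (not isolated)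
Conditions: O3, CH2Cl2, −78 °C (Sudan Red 7B end point); PPh3, −78 °C → rt; then 15, rt
Reagents that add atoms: none
Why: Ozonolysis cleaves only the electron-rich terminal alkene (the bromo-enone alkene is tetrasubstituted and electron-poor), and the stabilised ylide then turns the aldehyde into the E-trisubstituted enoate (Wittig reaction) without touching the hindered ketone or the oxirane stereocentres.

Step 12
Reactants: 19 hept-1-yne
Product: 21 (1E)-1-iodohept-1-ene, via alkenylalane 20 (not isolated)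
Conditions: iBu2AlH, hexane, 50 °C; then I2, THF, −50 °C → rt
Reagents that add atoms: iodine, II
Why: syn-Hydroalumination of the terminal alkyne places aluminium at C1, and iodinolysis of the C–Al bond proceeds with retention, fixing the E geometry.

Step 13
Reactants: 21 (1E)-1-iodohept-1-ene
Product: 23 tributyl[(1E)-hept-1-en-1-yl]stannane, via alkenyllithium 22 (not isolated)
Conditions: t-BuLi (2 equiv), Et2O, −78 °C; Bu3SnCl, −78 °C → rt
Reagents that add atoms: tributyltin chloride, CCCC[Sn](Cl)(CCCC)CCCC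
Why: Lithium–iodine exchange and stannylation both occur with retention of alkene geometry.

Step 14
Reactants: 18 tert-butyl (2E)-4-[(1S,6R)-3-bromo-4-(hydroxymethyl)-5,5-dimethoxy-2-oxo-7-oxabicyclo[4.1.0]hept-3-en-1-yl]-2-methylbut-2-enoate; 23 tributyl[(1E)-hept-1-en-1-yl]stannane
Product: 24 tert-butyl (2E)-4-[(1S,6R)-3-[(1E)-hept-1-en-1-yl]-4-(hydroxymethyl)-5,5-dimethoxy-2-oxo-7-oxabicyclo[4.1.0]hept-3-en-1-yl]-2-methylbut-2-enoate
Conditions: Pd2(dba)3 (5 mol %), AsPh3 (20 mol %), toluene, 100 °C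
Reagents that add atoms: none
Why: Stille cross-coupling in which zerovalent palladium inserts into the α-bromo-enone C–Br bond and the alkenyl group is transferred from tin with retention, under neutral conditions that spare the oxirane, the ketal, the ester and the free alcohol.

Step 15
Reactants: 24 tert-butyl (2E)-4-[(1S,6R)-3-[(1E)-hept-1-en-1-yl]-4-(hydroxymethyl)-5,5-dimethoxy-2-oxo-7-oxabicyclo[4.1.0]hept-3-en-1-yl]-2-methylbut-2-enoate
Product: 26 (2E)-4-[(1S,5S,6S)-3-[(1E)-hept-1-en-1-yl]-5-hydroxy-4-(hydroxymethyl)-2-oxo-7-oxabicyclo[4.1.0]hept-3-en-1-yl]-2-methylbut-2-enoic acid, via enedione acid 25 (not isolated)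
Conditions: CF3CO2H/CH2Cl2/H2O (10:10:1), 0 °C → rt; concentrate; then Me4NBH(OAc)3, MeCN/AcOH, −20 °C
Reagents that add atoms: water, O
Why: Aqueous acid hydrolyses the dimethyl ketal and cleaves the tert-butyl ester, and the primary hydroxyl then binds the triacetoxyborohydride and delivers hydride intramolecularly (hydroxyl-directed Saksena–Evans-type reduction) only to the adjacent C5 carbonyl on the face anti to the oxirane oxygen, giving the 5S alcohol cis to the epoxide while the C2 ketone stays untouched.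

## Compound list

1 | hydroquinone (benzene-1,4-diol) | Oc1ccc(O)cc1 | starting material
2 | 4-methoxyphenol | COc1ccc(O)cc1 | intermediate
3 | 2-bromo-4-methoxyphenol | COc1ccc(O)c(Br)c1 | intermediate
4 | allyl bromide (3-bromoprop-1-ene) | C=CCBr | starting material
5 | 2-bromo-4-methoxy-1-(prop-2-en-1-yloxy)benzene | COc1ccc(OCC=C)c(Br)c1 | intermediate
6 | [2-bromo-6-methoxy-3-(prop-2-en-1-yloxy)phenyl]lithium | COc1ccc(OCC=C)c(Br)c1[Li] | intermediate
7 | 2-bromo-6-methoxy-3-(prop-2-en-1-yloxy)benzaldehyde | COc1ccc(OCC=C)c(Br)c1C=O | intermediate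
8 | [2-bromo-6-methoxy-3-(prop-2-en-1-yloxy)phenyl]methanol | COc1ccc(OCC=C)c(Br)c1CO | intermediate
9 | 2-bromo-3-(hydroxymethyl)-4-methoxy-6-(prop-2-en-1-yl)phenol | COc1cc(CC=C)c(O)c(Br)c1CO | intermediate
10 | 2-bromo-3-(hydroxymethyl)-4,4-dimethoxy-6-(prop-2-en-1-yl)cyclohexa-2,5-dien-1-one | C=CCC1=CC(OC)(OC)C(CO)=C(Br)C1=O | intermediate
11 | (1S,6R)-3-bromo-4-(hydroxymethyl)-5,5-dimethoxy-1-(prop-2-en-1-yl)-7-oxabicyclo[4.1.0]hept-3-en-2-one | BrC1=C(CO)C(OC)(OC)[C@@H]2O[C@]2(CC=C)C1=O | intermediate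
12 | 2-bromopropanoyl bromide (racemic) | CC(Br)C(=O)Br | starting material
13 | tert-butyl 2-bromopropanoate (racemic) | CC(Br)C(=O)OC(C)(C)C | intermediate
14 | (1-tert-butoxy-1-oxopropan-2-yl)triphenylphosphonium bromide (racemic) | CC(C(=O)OC(C)(C)C)[P+](c1ccccc1)(c1ccccc1)c1ccccc1.[Br-] | intermediate
15 | tert-butyl 2-(triphenyl-λ5-phosphanylidene)propanoate | CC(=P(c1ccccc1)(c1ccccc1)c1ccccc1)C(=O)OC(C)(C)C | intermediate
16 | (1S,6R)-3-bromo-4-(hydroxymethyl)-5,5-dimethoxy-1-[(1,2,4-trioxolan-3-yl)methyl]-7-oxabicyclo[4.1.0]hept-3-en-2-one (both epimers at the trioxolane carbon) | BrC1=C(CO)C(OC)(OC)[C@@H]2O[C@]2(CC3OCOO3)C1=O | intermediate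
17 | 2-[(1S,6R)-3-bromo-4-(hydroxymethyl)-5,5-dimethoxy-2-oxo-7-oxabicyclo[4.1.0]hept-3-en-1-yl]acetaldehyde | BrC1=C(CO)C(OC)(OC)[C@@H]2O[C@]2(CC=O)C1=O | intermediate
18 | tert-butyl (2E)-4-[(1S,6R)-3-bromo-4-(hydroxymethyl)-5,5-dimethoxy-2-oxo-7-oxabicyclo[4.1.0]hept-3-en-1-yl]-2-methylbut-2-enoate | BrC1=C(CO)C(OC)(OC)[C@@H]2O[C@]2(C/C=C(\C)C(=O)OC(C)(C)C)C1=O | intermediate
19 | hept-1-yne | CCCCCC#C | starting material
20 | [(1E)-hept-1-en-1-yl]bis(2-methylpropyl)alumane | CCCCC/C=C/[Al](CC(C)C)CC(C)C | intermediate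
21 | (1E)-1-iodohept-1-ene | CCCCC/C=C/I | intermediate
22 | [(1E)-hept-1-en-1-yl]lithium | CCCCC/C=C/[Li] | intermediate
23 | tributyl[(1E)-hept-1-en-1-yl]stannane | CCCCC/C=C/[Sn](CCCC)(CCCC)CCCC | intermediate
24 | tert-butyl (2E)-4-[(1S,6R)-3-[(1E)-hept-1-en-1-yl]-4-(hydroxymethyl)-5,5-dimethoxy-2-oxo-7-oxabicyclo[4.1.0]hept-3-en-1-yl]-2-methylbut-2-enoate | CCCCC/C=C/C1=C(CO)C(OC)(OC)[C@@H]2O[C@]2(C/C=C(\C)C(=O)OC(C)(C)C)C1=O | intermediate
25 | (2E)-4-[(1S,6R)-3-[(1E)-hept-1-en-1-yl]-4-(hydroxymethyl)-2,5-dioxo-7-oxabicyclo[4.1.0]hept-3-en-1-yl]-2-methylbut-2-enoic acid | CCCCC/C=C/C1=C(CO)C(=O)[C@@H]2O[C@]2(C/C=C(\C)C(=O)O)C1=O | intermediate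
26 | (2E)-4-[(1S,5S,6S)-3-[(1E)-hept-1-en-1-yl]-5-hydroxy-4-(hydroxymethyl)-2-oxo-7-oxabicyclo[4.1.0]hept-3-en-1-yl]-2-methylbut-2-enoic acid | CCCCC/C=C/C1=C(CO)[C@H](O)[C@@H]2O[C@]2(C/C=C(\C)C(=O)O)C1=O | target

## Step count and risks

Total step count: 15. Longest linear sequence: 10 steps (1, 2, 3, 4, 5, 6, 7, 11, 14, 15, from hydroquinone). The ylide arm is steps 8–10 and the stannane arm is steps 12–13.

Steps most likely to fail:

Step 7 (asymmetric epoxidation with a free hydroxymethyl group). The substrate alkoxide may disturb the peroxide–tartrate aggregate and lower the enantiomeric excess. The fallback sets out from 10 and removes the alkoxide from the picture. Silylation with TBSCl and imidazole in CH2Cl2 gives 2-bromo-3-({[tert-butyl(dimethyl)silyl]oxy}methyl)-4,4-dimethoxy-6-(prop-2-en-1-yl)cyclohexa-2,5-dien-1-one F1. The same hydroperoxide–tartrate epoxidation, now on a neutral substrate, gives (1S,6R)-3-bromo-4-({[tert-butyl(dimethyl)silyl]oxy}methyl)-5,5-dimethoxy-1-(prop-2-en-1-yl)-7-oxabicyclo[4.1.0]hept-3-en-2-one F2. Desilylation with Et3N·3HF in THF comes back to the route at 11.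

Step 11 (ozonolysis and Wittig reaction through a β-epoxy aldehyde). Aldehyde 17 can open its oxirane by β-elimination before the ylide reacts. The fallback sets out from 9 and builds the side chain by olefin metathesis before dearomatisation, so no aldehyde is made. Cross-metathesis of 9 with tert-butyl methacrylate (second-generation Hoveyda–Grubbs catalyst, CH2Cl2, 40 °C) gives tert-butyl (2E)-4-[3-bromo-2-hydroxy-4-(hydroxymethyl)-5-methoxyphenyl]-2-methylbut-2-enoate F3. Oxidation with PhI(OAc)2 in MeOH gives tert-butyl (2E)-4-[5-bromo-4-(hydroxymethyl)-3,3-dimethoxy-6-oxocyclohexa-1,4-dien-1-yl]-2-methylbut-2-enoate F4. The tartrate epoxidation of step 7 applied to F4 comes back to the route at 18.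

Step 15 (acidolysis and regioselective reduction with the dienyl unit in place). The hydroxymethyl-dienone may cyclise or decompose in acid, and the labile ene-dione 25 must be reduced at one carbonyl only. The fallback sets out from 18 and moves the cross-coupling to the very end, so that acid and hydride meet only the robust bromo-enone. CF3CO2H/CH2Cl2/H2O gives (2E)-4-[(1S,6R)-3-bromo-4-(hydroxymethyl)-2,5-dioxo-7-oxabicyclo[4.1.0]hept-3-en-1-yl]-2-methylbut-2-enoic acid F5. Directed reduction with Me4NBH(OAc)3 gives (2E)-4-[(1S,5S,6S)-3-bromo-5-hydroxy-4-(hydroxymethyl)-2-oxo-7-oxabicyclo[4.1.0]hept-3-en-1-yl]-2-methylbut-2-enoic acid F6. Stille coupling of F6 with 23 (Pd2(dba)3, AsPh3, CuI, DMF, 45 °C) comes back to the route at 26.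

## Further compounds

F1 | step 7 | 2-bromo-3-({[tert-butyl(dimethyl)silyl]oxy}methyl)-4,4-dimethoxy-6-(prop-2-en-1-yl)cyclohexa-2,5-dien-1-one | C=CCC1=CC(OC)(OC)C(CO[Si](C)(C)C(C)(C)C)=C(Br)C1=O
F2 | step 7 | (1S,6R)-3-bromo-4-({[tert-butyl(dimethyl)silyl]oxy}methyl)-5,5-dimethoxy-1-(prop-2-en-1-yl)-7-oxabicyclo[4.1.0]hept-3-en-2-one | BrC1=C(CO[Si](C)(C)C(C)(C)C)C(OC)(OC)[C@@H]2O[C@]2(CC=C)C1=O
F3 | step 11 | tert-butyl (2E)-4-[3-bromo-2-hydroxy-4-(hydroxymethyl)-5-methoxyphenyl]-2-methylbut-2-enoate | COc1cc(C/C=C(\C)C(=O)OC(C)(C)C)c(O)c(Br)c1CO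
F4 | step 11 | tert-butyl (2E)-4-[5-bromo-4-(hydroxymethyl)-3,3-dimethoxy-6-oxocyclohexa-1,4-dien-1-yl]-2-methylbut-2-enoate | O=C1C(Br)=C(CO)C(OC)(OC)C=C1C/C=C(\C)C(=O)OC(C)(C)C
F5 | step 15 | (2E)-4-[(1S,6R)-3-bromo-4-(hydroxymethyl)-2,5-dioxo-7-oxabicyclo[4.1.0]hept-3-en-1-yl]-2-methylbut-2-enoic acid | BrC1=C(CO)C(=O)[C@@H]2O[C@]2(C/C=C(\C)C(=O)O)C1=O
F6 | step 15 | (2E)-4-[(1S,5S,6S)-3-bromo-5-hydroxy-4-(hydroxymethyl)-2-oxo-7-oxabicyclo[4.1.0]hept-3-en-1-yl]-2-methylbut-2-enoic acid | BrC1=C(CO)[C@H](O)[C@@H]2O[C@]2(C/C=C(\C)C(=O)O)C1=O
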